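**Strategy.** The oxolane ring is cut at C2–C3 (and at its mirror bond C4–C5). The key step exploits that C2 and C5, the two aryl-bearing carbons flanking O1, are an aryl aldehyde carbon and an aryl carbinol carbon in disguise, and that the C4 branch is a masked formyl group: a Prins–pinacol rearrangement of a 2,4-diaryl-5-alkenyl-1,3-dioxolane forms both ring C–C bonds, the oxolane and three stereocentres in one operation. Base then epimerises the formyl carbon, and a cis-fused lactol traps the C3/C4-cis isomer; reduction gives the meso diol, so racemic intermediates suffice. Acetylation and hydrogenolysis of four benzyl ethers complete the route.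

Key step: step 5

Remark: the target is a meso compound (mirror plane through O1 and the midpoint of C3–C4), so every chiral intermediate is used as the racemate and its SMILES shows one enantiomer. Oxolane numbering throughout: O1, C2 (aryl), C3 (CH2OAc branch), C4 (second one-carbon branch), C5 (aryl).

Step 1
Reactants: 1 acrolein
Product: 2 3-bromoprop-1-enyl acetate (E/Z mixture)
Conditions: AcBr, ZnCl2 (cat.), CH2Cl2, −20 °C → rt
Reagents that add atoms: acetyl bromide, CC(=O)Br
Why: Lewis-acid-catalysed 1,4-addition of the acyl bromide to the enal (O-acylation with bromide delivery to the β-carbon) should give the γ-bromo enol acetate; its geometry is irrelevant for the next step.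

Step 2
Reactants: 3 3,4-bis(benzyloxy)benzaldehyde; 2 3-bromoprop-1-enyl acetate
Product: 5 1-[3,4-bis(benzyloxy)phenyl]but-3-ene-1,2-diol (racemic syn/anti mixture), via monoacetate 4 (not isolated)
Conditions: In powder, THF, rt; then K2CO3 (cat.), MeOH, rt
Reagents that add atoms: none
Why: Barbier-type α-acetoxyallylation, in which the 3-acetoxyallylindium species adds through its oxygen-bearing γ-carbon, followed by methanolysis of the acetate; both diol diastereomers are usable because the allylic carbinol carbon later becomes the formyl carbon.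

Step 3
Reactants: 5 1-[3,4-bis(benzyloxy)phenyl]but-3-ene-1,2-diol; 3 3,4-bis(benzyloxy)benzaldehyde
Product: 6 2,4-bis[3,4-bis(benzyloxy)phenyl]-5-ethenyl-1,3-dioxolane (stereoisomer mixture)
Conditions: PPTS (cat.), benzene, reflux, Dean–Stark
Reagents that add atoms: none
Why: Acid-catalysed acetalisation with azeotropic removal of water; the configuration of the new acetal carbon is uncontrolled and irrelevant, since this carbon becomes planar in step 5.

Step 4
Reactants: 6 2,4-bis[3,4-bis(benzyloxy)phenyl]-5-ethenyl-1,3-dioxolane; 7 (Z)-but-2-ene-1,4-diyl diacetate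
Product: 8 (E)-3-{2,5-bis[3,4-bis(benzyloxy)phenyl]-1,3-dioxolan-4-yl}prop-2-en-1-yl acetate (stereoisomer mixture at the dioxolane)
Conditions: second-generation Grubbs catalyst (5 mol%), excess 7, CH2Cl2, 40 °C
Reagents that add atoms: none
Why: Olefin cross-metathesis of the hindered allylic-oxygenated vinyl group with the symmetric diacetate should install the CH2OAc arm with the E geometry favoured under the reversible conditions; this geometry later sets the C2/C3 trans relation.

Step 5
Reactants: 8 (E)-3-{2,5-bis[3,4-bis(benzyloxy)phenyl]-1,3-dioxolan-4-yl}prop-2-en-1-yl acetate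
Product: 9 {2,5-cis-bis[3,4-bis(benzyloxy)phenyl]-4-formyloxolan-3-yl}methyl acetate (racemic; 2,3-trans; 3,4-trans; 4,5-cis)
Conditions: SnCl4, CH2Cl2, −78 → −20 °C
Reagents that add atoms: none
Why: SnCl4 opens the acetal at the allylic oxygen to give the aryl-stabilised E-oxocarbenium ion on the benzylic oxygen; its carbon is attacked by the CH2OAc-bearing alkene carbon through a chair transition state (6-endo-trig Prins closure to an oxan-4-yl cation), and the ring C–C bond of the neighbouring tin-bound carbinol then migrates to the cationic carbon (pinacol shift), which contracts the oxane to the oxolane and turns the carbinol carbon into the formyl group. The closest known reaction type is the Prins–pinacol rearrangement of 4-alkenyl-1,3-dioxolanes to 3-acyloxolanes; a 2-oxonia-Cope shift followed by 5-(enolexo)-endo-trig aldol closure is the alternative pathway and leads to the same product. The chair controls three new stereocentres: both aryl groups next to oxygen sit equatorial, which gives the 2,5-cis relation; the E alkene places CH2OAc equatorial and therefore trans to the aryl group on the neighbouring carbon; the migrating bond delivers the formyl group cis to its neighbouring aryl group, the one relation that step 6 inverts. The step needs the productive mode of acetal opening and clean transfer of alkene geometry: the oxocarbenium ion on the allylic oxygen has no cyclisation path and returns to the acetal, and all stereoisomers of 8 converge because the acetal carbon becomes planar and the alkenyl-bearing carbinol carbon ends as the formyl carbon.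

Step 6
Reactants: 9 {2,5-cis-bis[3,4-bis(benzyloxy)phenyl]-4-formyloxolan-3-yl}methyl acetate
Product: 12 [(2R,3S,4R,5S)-2,5-bis[3,4-bis(benzyloxy)phenyl]oxolane-3,4-diyl]dimethanol (meso diol), via hydroxy aldehyde 10 (not isolated), via cis-fused lactol 11 (not isolated)
Conditions: K2CO3, MeOH, rt; then NaBH4, 0 °C
Reagents that add atoms: none
Why: Carbonate-mediated methanolysis frees the primary alcohol and enolisation epimerises C4, the cis isomer being withdrawn as the cis-fused lactol (a trans-fused bicyclo[3.3.0] lactol is too strained to form), and NaBH4 then reduces the lactol through its open form faster than the aldehyde can re-enolise, so C4 ends cis to C3 and trans to the C5 aryl group under thermodynamic control.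

Step 7
Reactants: 12 [(2R,3S,4R,5S)-2,5-bis[3,4-bis(benzyloxy)phenyl]oxolane-3,4-diyl]dimethanol
Product: 13 [(2R,3S,4R,5S)-2,5-bis[3,4-bis(benzyloxy)phenyl]oxolane-3,4-diyl]bis(methylene) diacetate (meso)
Conditions: Ac2O, pyridine, DMAP (cat.), CH2Cl2, rt
Reagents that add atoms: acetic anhydride, CC(=O)OC(C)=O
Why: DMAP-catalysed acylation of the two equivalent primary alcohols; no stereocentre is touched.

Step 8
Reactants: 13 [(2R,3S,4R,5S)-2,5-bis[3,4-bis(benzyloxy)phenyl]oxolane-3,4-diyl]bis(methylene) diacetate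
Product: 14 [(2R,3S,4R,5S)-2,5-bis(3,4-dihydroxyphenyl)oxolane-3,4-diyl]bis(methylene) diacetate (meso; CNP0416169.1)
Conditions: H2 (1 atm), 10% Pd/C, EtOAc, rt
Reagents that add atoms: none
Why: Hydrogenolysis of the four benzyl aryl ethers under neutral conditions should be much faster than cleavage of the ring benzylic C–O bonds and leaves the alkyl acetates untouched.

**Compound list**

1 | acrolein | C=CC=O | starting material
2 | 3-bromoprop-1-enyl acetate (E/Z mixture) | CC(=O)OC=CCBr | intermediate
3 | 3,4-bis(benzyloxy)benzaldehyde | O=Cc1ccc(OCc2ccccc2)c(OCc2ccccc2)c1 | starting material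
4 | 1-[3,4-bis(benzyloxy)phenyl]-1-hydroxybut-3-en-2-yl acetate (diastereomer mixture, partly acetyl-migrated) | CC(=O)OC(C=C)C(O)c1ccc(OCc2ccccc2)c(OCc2ccccc2)c1 | intermediate (not isolated)
5 | 1-[3,4-bis(benzyloxy)phenyl]but-3-ene-1,2-diol (racemic syn/anti mixture) | OC(C=C)C(O)c1ccc(OCc2ccccc2)c(OCc2ccccc2)c1 | intermediate
6 | 2,4-bis[3,4-bis(benzyloxy)phenyl]-5-ethenyl-1,3-dioxolane (stereoisomer mixture) | C=CC1OC(c2ccc(OCc3ccccc3)c(OCc3ccccc3)c2)OC1c1ccc(OCc2ccccc2)c(OCc2ccccc2)c1 | intermediate
7 | (Z)-but-2-ene-1,4-diyl diacetate | CC(=O)OC/C=C\COC(C)=O | starting material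
8 | (E)-3-{2,5-bis[3,4-bis(benzyloxy)phenyl]-1,3-dioxolan-4-yl}prop-2-en-1-yl acetate (stereoisomer mixture at the dioxolane) | CC(=O)OC/C=C/C1OC(c2ccc(OCc3ccccc3)c(OCc3ccccc3)c2)OC1c1ccc(OCc2ccccc2)c(OCc2ccccc2)c1 | intermediate
9 | {2,5-cis-bis[3,4-bis(benzyloxy)phenyl]-4-formyloxolan-3-yl}methyl acetate (racemic; CH2OAc trans and CHO cis to the neighbouring aryl group) | CC(=O)OC[C@@H]1[C@@H](C=O)[C@@H](c2ccc(OCc3ccccc3)c(OCc3ccccc3)c2)O[C@H]1c1ccc(OCc2ccccc2)c(OCc2ccccc2)c1 | intermediate
10 | 2,5-cis-bis[3,4-bis(benzyloxy)phenyl]-4-(hydroxymethyl)oxolane-3-carbaldehyde (racemic; CHO cis to the neighbouring aryl group, trans to CH2OH) | OC[C@@H]1[C@@H](C=O)[C@@H](c2ccc(OCc3ccccc3)c(OCc3ccccc3)c2)O[C@H]1c1ccc(OCc2ccccc2)c(OCc2ccccc2)c1 | intermediate (not isolated)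
11 | 4,6-bis[3,4-bis(benzyloxy)phenyl]tetrahydro-1H,3H-furo[3,4-c]furan-1-ol (racemic; cis-fused, both aryl groups exo, anomer mixture) | OC1OC[C@@H]2[C@H]1[C@@H](c1ccc(OCc3ccccc3)c(OCc3ccccc3)c1)O[C@H]2c1ccc(OCc2ccccc2)c(OCc2ccccc2)c1 | intermediate (not isolated)
12 | [(2R,3S,4R,5S)-2,5-bis[3,4-bis(benzyloxy)phenyl]oxolane-3,4-diyl]dimethanol (meso) | OC[C@@H]1[C@H](CO)[C@@H](c2ccc(OCc3ccccc3)c(OCc3ccccc3)c2)O[C@H]1c1ccc(OCc2ccccc2)c(OCc2ccccc2)c1 | intermediate
13 | [(2R,3S,4R,5S)-2,5-bis[3,4-bis(benzyloxy)phenyl]oxolane-3,4-diyl]bis(methylene) diacetate (meso) | CC(=O)OC[C@@H]1[C@H](COC(C)=O)[C@@H](c2ccc(OCc3ccccc3)c(OCc3ccccc3)c2)O[C@H]1c1ccc(OCc2ccccc2)c(OCc2ccccc2)c1 | intermediate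
14 | [(2R,3S,4R,5S)-2,5-bis(3,4-dihydroxyphenyl)oxolane-3,4-diyl]bis(methylene) diacetate (meso) | CC(=O)OC[C@@H]1[C@H](COC(C)=O)[C@@H](c2ccc(O)c(O)c2)O[C@H]1c1ccc(O)c(O)c1 | target

**Step count.** Total: 8 steps. Longest linear sequence: 8 steps (1 → 2 → 5 → 6 → 8 → 9 → 12 → 13 → 14).

**Steps most likely to fail**

1. Step 5. The very electron-rich aryl groups may divert the cation: ionisation of a benzylic C–O bond, capture of the oxocarbenium ion by an arene ring, or reversible ring opening of the product that erodes the 2,5-cis relation. The allylic acetate also lowers the nucleophilicity of the alkene. Fallback by 1,3-dipolar cycloaddition, setting out from 3 and coming back at 12: reductive coupling of 3 (TiCl4, Zn, THF, reflux) should give (E)-1,2-bis[3,4-bis(benzyloxy)phenyl]ethene F1. Epoxidation with dimethyldioxirane in acetone gives trans-2,3-bis[3,4-bis(benzyloxy)phenyl]oxirane F2. Irradiation of F2 with catalytic 9,10-dicyanoanthracene in MeCN in the presence of maleic anhydride opens the oxirane C–C bond by photoinduced electron transfer to the carbonyl ylide, which adds to the dipolarophile; the exo adduct, cis-fused 4,6-bis[3,4-bis(benzyloxy)phenyl]tetrahydro-1H,3H-furo[3,4-c]furan-1,3-dione F3, would be separated from the endo isomer. Reduction of F3 with LiAlH4 in THF gives 12.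

2. Step 4. Incomplete E selectivity and self-metathesis of the hindered vinyl dioxolane would carry a Z isomer forward, which leads to the all-cis oxolane. Fallback with the alkene geometry fixed by olefination, setting out from 3 and coming back at 8: Horner–Wadsworth–Emmons reaction of 3 with triethyl 4-phosphonocrotonate (LiN(SiMe3)2, THF) gives ethyl (2E,4E)-5-[3,4-bis(benzyloxy)phenyl]penta-2,4-dienoate F4. Dihydroxylation (OsO4 cat., NMO, acetone/water) should occur at the distal, more electron-rich 4,5-alkene and give the syn diol ethyl (E)-5-[3,4-bis(benzyloxy)phenyl]-4,5-dihydroxypent-2-enoate F5. Acetalisation with 3 (PPTS, benzene, Dean–Stark) gives ethyl (E)-3-{2,5-bis[3,4-bis(benzyloxy)phenyl]-1,3-dioxolan-4-yl}prop-2-enoate F6. Reduction with iBu2AlH (CH2Cl2, −78 °C) gives the allylic alcohol (E)-3-{2,5-bis[3,4-bis(benzyloxy)phenyl]-1,3-dioxolan-4-yl}prop-2-en-1-ol F7, and acetylation (Ac2O, pyridine) gives 8 as the pure E isomer (4,5-trans dioxolane).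

3. Step 6. Hydride delivery may compete with epimerisation, so that the trans hydroxy aldehyde is reduced before it has passed into the lactol; base may also open the oxolane by β-elimination. Fallback that stores the configuration in a lactone, setting out from 9 and coming back at 12: K2CO3 in MeOH is used alone and lactol 11 is isolated. Oxidation with PhI(OAc)2 and catalytic TEMPO in CH2Cl2 gives the cis-fused lactone 4,6-bis[3,4-bis(benzyloxy)phenyl]tetrahydro-1H,3H-furo[3,4-c]furan-1-one F8, which cannot epimerise to a trans ring fusion. Reduction of F8 with LiAlH4 in THF gives 12.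

**Further compounds**

F1 | step 5 | (E)-1,2-bis[3,4-bis(benzyloxy)phenyl]ethene | C(=C/c1ccc(OCc2ccccc2)c(OCc2ccccc2)c1)\c1ccc(OCc2ccccc2)c(OCc2ccccc2)c1
F2 | step 5 | trans-2,3-bis[3,4-bis(benzyloxy)phenyl]oxirane (racemic) | c1cc(OCc3ccccc3)c(OCc3ccccc3)cc1[C@@H]2[C@H](O2)c1ccc(OCc3ccccc3)c(OCc3ccccc3)c1
F3 | step 5 | 4,6-bis[3,4-bis(benzyloxy)phenyl]tetrahydro-1H,3H-furo[3,4-c]furan-1,3-dione (meso; cis-fused, aryl groups exo) | O=C1OC(=O)[C@@H]2[C@H]1[C@@H](c1ccc(OCc3ccccc3)c(OCc3ccccc3)c1)O[C@H]2c1ccc(OCc2ccccc2)c(OCc2ccccc2)c1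
F4 | step 4 | ethyl (2E,4E)-5-[3,4-bis(benzyloxy)phenyl]penta-2,4-dienoate | CCOC(=O)/C=C/C=C/c1ccc(OCc2ccccc2)c(OCc2ccccc2)c1
F5 | step 4 | ethyl (E)-5-[3,4-bis(benzyloxy)phenyl]-4,5-dihydroxypent-2-enoate (racemic syn diol) | CCOC(=O)/C=C/[C@@H](O)[C@H](O)c1ccc(OCc2ccccc2)c(OCc2ccccc2)c1
F6 | step 4 | ethyl (E)-3-{2,5-bis[3,4-bis(benzyloxy)phenyl]-1,3-dioxolan-4-yl}prop-2-enoate (racemic; 4,5-trans, acetal epimers) | CCOC(=O)/C=C/[C@H]1OC(c2ccc(OCc3ccccc3)c(OCc3ccccc3)c2)O[C@@H]1c1ccc(OCc2ccccc2)c(OCc2ccccc2)c1
F7 | step 4 | (E)-3-{2,5-bis[3,4-bis(benzyloxy)phenyl]-1,3-dioxolan-4-yl}prop-2-en-1-ol (racemic; 4,5-trans, acetal epimers) | OC/C=C/[C@H]1OC(c2ccc(OCc3ccccc3)c(OCc3ccccc3)c2)O[C@@H]1c1ccc(OCc2ccccc2)c(OCc2ccccc2)c1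
F8 | step 6 | 4,6-bis[3,4-bis(benzyloxy)phenyl]tetrahydro-1H,3H-furo[3,4-c]furan-1-one (racemic; cis-fused, aryl groups exo) | O=C1OC[C@@H]2[C@H]1[C@@H](c1ccc(OCc3ccccc3)c(OCc3ccccc3)c1)O[C@H]2c1ccc(OCc2ccccc2)c(OCc2ccccc2)c1
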